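The runs were computed for substances that don't exist; scatter was added.

The target in this flask reads 38.7% at 20.0 min and 15.8% at 90.0 min. The south run is this very flask followed so far, so the question is what a remedy at 1.5 h can still do.

- south: substrate 1.1 M; coupling partner 1.21 M; free catalyst 200 mM; temperature 70 °C; the very flask that is asked about, followed so far
- flask: substrate 1.1 M; coupling partner 1.21 M; free catalyst 200 mM; temperature 70 °C; time 1.5 h

- south (time / min: target / %): 20.0: 38.7; 40.0: 28.9; 50.0: 23.5; 80.0: 15.6; 90.0: 15.8

(standard deviation of a reading: 1 percentage point)

- red: at 1.5 h add coupling partner, 50.0% of the amount charged, then wait 50 min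
- grey: at 1.5 h add free catalyst, 100% of the amount charged, then wait 50 min
- blue: change nothing and wait 50 min more
- ochre: at 1.5 h raise the temperature by 15 K, then wait 50 min
- violet: at 1.5 h take out 90% of the by-product then present, then wait 50 min

- additions bring no volume worth counting
- a reading or a percentage of target counts all its forms, free or not
- the earlier runs do not show what temperature does; that part of a forecast is a guess

* target, in percent of the substrate first charged, at 1.5 h
* the remedy with the largest gain of target, or "none" below 2 percentage points (red / grey / blue / ochre / violet / none)
* target present, in percent of the substrate first charged, after ochre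
* target present, in percent of the substrate first charged, after violet

Our reckoning starts from a supposition: by-product arises with target in equal measure and then consumes it. Both would then stand at the same fraction y of the charge, and the loss per minute would go as y squared, a second-order decay. Such a law needs no integrating, since the reciprocal of y climbs in a straight line.

So we read the table through its reciprocals. The first three rows give 2.58, 3.46 and 4.26. The last two rows stand level within the scatter, so we take their mean, 6.37 at 85.0 min. From the first row to that mean, the line gives the loss constant, the rise of the reciprocal of the target fraction per minute 0.0582 min⁻¹, a reading with the scatter of the readings in it.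

We then use both ends of the line. Walked forward to 1.5 h, it gives 15.0%. Walked back to the start, it gives 70.5%, the fraction the line begins from, so on our supposition about 29.5% of the substrate looks unturned.

Something stopped early, then. We bet on red: coupling partner is spent as it works and was charged at 1.10 equivalents, while catalyst should come back. With by-product cut to a tenth, the same law leaves 14.4% after violet.

The forecast, holding that “the substrate has probably been used up early”, says 15%, best none, 5% after ochre and 7% after violet. We part from it on best and on violet.

The flask gives 15.5%, best red with a gain of 5.8 percentage points, 6.68% after ochre and 15.0% after violet.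

    coupling partner → decomposed reagent (k = 0.130 min⁻¹, Ea = 94.0 kJ mol⁻¹)
    substrate + free catalyst → catalyst intermediate A (k = 47.0 M⁻¹ min⁻¹, Ea = 61.0 kJ mol⁻¹)
    catalyst intermediate C → free catalyst + target (k = 1.20 min⁻¹, Ea = 104 kJ mol⁻¹)
    crystals ⇌ target, rate k4*(cs4 - [target]) while solid is left; crystals form when [target] > cs4 (solubility = 0.640 M, k = 8.10 min⁻¹)
    catalyst intermediate B → by-product + catalyst intermediate C (k = 1.20 min⁻¹, Ea = 103 kJ mol⁻¹)
    coupling partner + catalyst intermediate A → catalyst intermediate B (k = 0.990 M⁻¹ min⁻¹, Ea = 69.0 kJ mol⁻¹)
    target + by-product → side product (k = 0.0500 M⁻¹ min⁻¹, Ea = 77.0 kJ mol⁻¹)
    (constants at 70 °C)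

At 3.46 min in this flask, coupling partner has a half-life of 5.3 min by decomposition, far shorter than the 59 min of target by its step with by-product. At 90.0 min coupling partner, the limiting reagent, stands at 0% with substrate at 30.9%. Carried on from 15.5%, the loss constant gives 1.87% at 900 min, where this flask holds 1.96%.

For the neighbour with 0.44 M of substrate, we scale the constant with the charge, which gives 0.0233 min⁻¹. Starting that neighbour from its whole charge as target gives 32.3% at 1.5 h, and its computed result is 35.0%.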